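**Plan**
- Retrosynthetic cuts: (a) the side-chain aryl ether C–O bond and the carbinol C–H; (b) the oxolane C2–H bond (hemiketal reduction) and the C5–aryl bond; (c) the bond between oxolane C2 and the 3,4-dimethoxyphenyl ring, which leads back to meso-2,3-dimethylsuccinic anhydride.
- Enabling feature: ring carbons C2–C3–C4–C5 of the all-cis oxolane, with cis methyls on C3/C4 and an oxygenated benzylic carbon at each end, are a masked meso-2,3-dimethylsuccinyl unit. The ring is meso apart from one remote para-oxygen substituent, so choosing which enantiotopic anhydride carbonyl receives the 3,4-dimethoxyphenyl group fixes the absolute configuration of the whole ring.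
- Forward order: the anhydride ring is opened by enantioselective aryl–acyl coupling; the acid is taken to the aldehyde; the second aryl is added at C5; the oxolane closes as a hemiketal and is reduced; the phenol is freed; the side chain is attached by SN2 etherification and ketone reduction.
- Stereochemistry: C3/C4 from the meso anhydride plus a chiral rhodium catalyst; C5 by Felkin–Anh addition; C2 by hydride attack anti to three cis substituents; the ether carbon from (R)-lactate with inversion; the carbinol by chelation-controlled reduction.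

Key step: step 2

Assumption: the antipode of the phosphoramidite ligand that arylates the carbonyl bonded to the (S)-configured ring carbon of 2 is identified in a first small run and used throughout.

Step 1
Reactants: 1 meso-2,3-dimethylsuccinic acid
Product: 2 cis-3,4-dimethyloxolane-2,5-dione (meso-2,3-dimethylsuccinic anhydride)
Conditions: AcCl, reflux
Reagents that add atoms: none
Why: Cyclodehydration of a 1,4-diacid to the five-membered anhydride through a mixed anhydride is mild enough to keep the cis (meso) relationship of the two methyl groups.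

Step 2
Reactants: 2 cis-3,4-dimethyloxolane-2,5-dione; 3 4-bromo-1,2-dimethoxybenzene
Product: 6 (2R,3S)-4-(3,4-dimethoxyphenyl)-2,3-dimethyl-4-oxobutanoic acid, via (3,4-dimethoxyphenyl)lithium 4 (not isolated), via (3,4-dimethoxyphenyl)zinc chloride 5 (not isolated)
Conditions: 3, n-BuLi, THF, −78 °C; ZnCl2, −78 °C → rt; then 2, [Rh(cod)Cl]2 (cat.), TADDOL-derived dimethylphosphoramidite ligand (cat.), THF, 50 °C; aq. HCl
Reagents that add atoms: none
Why: The monovalent rhodium–phosphoramidite complex inserts into one of the two enantiotopic acyl C–O bonds of meso anhydride 2 to give an acyl rhodium carboxylate, and aryl transfer from zinc reagent 5 followed by C–C reductive elimination forms the aryl ketone and releases the zinc carboxylate of 6. The closest known reaction type is the rhodium- or palladium-catalysed enantioselective desymmetrising cross-coupling of cyclic meso anhydrides, cis-2,3-dimethylsuccinic anhydride included, with organozinc reagents made in situ from aryl bromides. No ring is closed; the anhydride ring is opened and both methyl-bearing stereocentres are carried over unchanged from the meso starting material. No new stereocentre is formed, but the chiral ligand decides which carbonyl is arylated and so fixes the absolute configuration (2R,3S), which becomes C4 and C3 of the oxolane. The step needs enantiotopic group selection (from the ligand), mono-arylation (the first acyl transfer leaves the second carbonyl as an unreactive zinc carboxylate, and the aryl zinc halide does not add to the ketone) and no epimerisation alpha to the new ketone (neutral, non-basic zinc reagent); the position of the new bond on the arene is fixed by the bromide of 3.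

Step 3
Reactants: 6 (2R,3S)-4-(3,4-dimethoxyphenyl)-2,3-dimethyl-4-oxobutanoic acid
Product: 7 S-ethyl (2R,3S)-4-(3,4-dimethoxyphenyl)-2,3-dimethyl-4-oxobutanethioate
Conditions: EtSH, DCC, DMAP (cat.), CH2Cl2, 0 °C
Reagents that add atoms: ethanethiol, CCS
Why: Carbodiimide-mediated thioesterification (Steglich type) at low temperature activates only the carboxyl group and should leave the ketone and both alpha stereocentres untouched.

Step 4
Reactants: 7 S-ethyl (2R,3S)-4-(3,4-dimethoxyphenyl)-2,3-dimethyl-4-oxobutanethioate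
Product: 8 (2R,3S)-4-(3,4-dimethoxyphenyl)-2,3-dimethyl-4-oxobutanal
Conditions: Et3SiH, Pd/C (palladium on carbon), acetone, rt
Reagents that add atoms: none
Why: Fukuyama reduction (zerovalent palladium inserts into the C–S bond, silane transfers hydride, reductive elimination gives the aldehyde) is neutral and chemoselective for the thioester over the aryl ketone, so the aldehyde should form without reduction of the ketone or epimerisation; 8 is used crude.

Step 5
Reactants: 8 (2R,3S)-4-(3,4-dimethoxyphenyl)-2,3-dimethyl-4-oxobutanal; 9 1-(benzyloxy)-4-bromo-2-methoxybenzene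
Product: 12 (3S,4R,5S)-5-[4-(benzyloxy)-3-methoxyphenyl]-2-(3,4-dimethoxyphenyl)-3,4-dimethyloxolan-2-ol (hemiketal, both C2 epimers, in equilibrium with the open hydroxy ketone), via [4-(benzyloxy)-3-methoxyphenyl]lithium 10 (not isolated), via [4-(benzyloxy)-3-methoxyphenyl]titanium triisopropoxide 11 (not isolated)
Conditions: 9, n-BuLi, THF, −78 °C; ClTi(OiPr)3, −78 → −30 °C; then 8, −78 → −20 °C; aq. NH4Cl
Reagents that add atoms: none
Why: The non-basic aryltitanium reagent adds to the aldehyde and not to the hindered aryl ketone, and Felkin–Anh 1,2-addition (the large CH(CH3)C(O)Ar group anti to the incoming aryl) should set C5 as S, that is with the aryl cis to the C4 methyl in the ring that forms when the new hydroxyl closes onto the ketone.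

Step 6
Reactants: 12 (3S,4R,5S)-5-[4-(benzyloxy)-3-methoxyphenyl]-2-(3,4-dimethoxyphenyl)-3,4-dimethyloxolan-2-ol
Product: 14 (2R,3S,4R,5S)-5-[4-(benzyloxy)-3-methoxyphenyl]-2-(3,4-dimethoxyphenyl)-3,4-dimethyloxolane (all-cis), via 2-aryl oxocarbenium ion 13 (not isolated)
Conditions: Et3SiH, BF3·OEt2, CH2Cl2, −78 °C
Reagents that add atoms: none
Why: Lewis-acid ionisation of the cyclic hemiketal gives the aryl-stabilised oxocarbenium ion and ionic hydrogenation delivers hydride to the face opposite the C3 methyl, C4 methyl and C5 aryl groups, which should set C2 as R and give the all-cis ring; the low temperature suppresses C3 epimerisation through the cyclic enol ether.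

Step 7
Reactants: 14 (2R,3S,4R,5S)-5-[4-(benzyloxy)-3-methoxyphenyl]-2-(3,4-dimethoxyphenyl)-3,4-dimethyloxolane
Product: 15 4-[(2S,3R,4S,5R)-5-(3,4-dimethoxyphenyl)-3,4-dimethyloxolan-2-yl]-2-methoxyphenol
Conditions: H2 (1 atm), Pd/C (palladium on carbon), EtOAc, rt
Reagents that add atoms: none
Why: Hydrogenolysis of the benzyl aryl ether is much faster than cleavage of the benzylic C–O bonds of the oxolane, which are known to tolerate this catalyst, so the phenol should be freed with the ring intact.

Step 8
Reactants: 16 methyl (2R)-2-hydroxypropanoate (methyl (R)-lactate)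
Product: 17 (2R)-2-hydroxy-N-methoxy-N-methylpropanamide
Conditions: MeNH(OMe)·HCl, i-PrMgCl, THF, −20 → 0 °C
Reagents that add atoms: N,O-dimethylhydroxylamine hydrochloride, CNOC.Cl
Why: Aminolysis of the ester by the magnesium amide gives the Weinreb amide without touching the stereocentre.

Step 9
Reactants: 17 (2R)-2-hydroxy-N-methoxy-N-methylpropanamide; 3 4-bromo-1,2-dimethoxybenzene
Product: 19 (2R)-1-(3,4-dimethoxyphenyl)-2-hydroxypropan-1-one, via (3,4-dimethoxyphenyl)magnesium bromide 18 (not isolated)
Conditions: 3, Mg, THF (→ 18, 2.2 equiv); then 17, THF, 0 °C → rt; aq. NH4Cl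
Reagents that add atoms: none
Why: Weinreb ketone synthesis: the first equivalent of Grignard reagent deprotonates the hydroxyl and the second adds once to the amide, the stable magnesium chelate preventing over-addition and enolisation, so the (R) centre should be retained.

Step 10
Reactants: 19 (2R)-1-(3,4-dimethoxyphenyl)-2-hydroxypropan-1-one
Product: 20 (2R)-1-(3,4-dimethoxyphenyl)-1-oxopropan-2-yl 4-methylbenzenesulfonate
Conditions: TsCl, Et3N, DMAP (cat.), CH2Cl2, 0 °C
Reagents that add atoms: 4-methylbenzenesulfonyl chloride, Cc1ccc(cc1)S(Cl)(=O)=O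
Why: O-Sulfonylation of the secondary alcohol proceeds at oxygen with retention at carbon and gives an alpha-keto sulfonate activated for SN2 displacement.

Step 11
Reactants: 15 4-[(2S,3R,4S,5R)-5-(3,4-dimethoxyphenyl)-3,4-dimethyloxolan-2-yl]-2-methoxyphenol; 20 (2R)-1-(3,4-dimethoxyphenyl)-1-oxopropan-2-yl 4-methylbenzenesulfonate
Product: 21 (2S)-1-(3,4-dimethoxyphenyl)-2-{4-[(2S,3R,4S,5R)-5-(3,4-dimethoxyphenyl)-3,4-dimethyloxolan-2-yl]-2-methoxyphenoxy}propan-1-one
Conditions: Cs2CO3, MeCN, 0 °C → rt
Reagents that add atoms: none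
Why: Williamson etherification: the caesium phenoxide displaces the carbonyl-activated secondary tosylate by SN2 with inversion (R to S), and the mild base and low temperature should limit enolisation of the product ketone.

Step 12
Reactants: 21 (2S)-1-(3,4-dimethoxyphenyl)-2-{4-[(2S,3R,4S,5R)-5-(3,4-dimethoxyphenyl)-3,4-dimethyloxolan-2-yl]-2-methoxyphenoxy}propan-1-one
Product: 22 (1R,2S)-1-(3,4-dimethoxyphenyl)-2-{4-[(2S,3R,4S,5R)-5-(3,4-dimethoxyphenyl)-3,4-dimethyloxolan-2-yl]-2-methoxyphenoxy}propan-1-ol
Conditions: Zn(BH4)2, Et2O, −30 → 0 °C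
Reagents that add atoms: none
Why: Chelation-controlled (Cram chelate) reduction: zinc bridges the carbonyl oxygen and the guaiacyl ether oxygens, and hydride adds from the side of the small hydrogen, which should give the anti (erythro) alcohol with the carbinol carbon R.

**Compound list**
1 | meso-2,3-dimethylsuccinic acid, (2R,3S) | OC(=O)[C@H](C)[C@H](C)C(=O)O | starting material
2 | cis-3,4-dimethyloxolane-2,5-dione, (3R,4S), meso | C[C@H]1C(=O)OC(=O)[C@H]1C | intermediate
3 | 4-bromo-1,2-dimethoxybenzene | COc1ccc(Br)cc1OC | starting material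
4 | (3,4-dimethoxyphenyl)lithium | COc1ccc([Li])cc1OC | intermediate
5 | (3,4-dimethoxyphenyl)zinc chloride | COc1ccc([Zn]Cl)cc1OC | intermediate
6 | (2R,3S)-4-(3,4-dimethoxyphenyl)-2,3-dimethyl-4-oxobutanoic acid | COc1ccc(C(=O)[C@@H](C)[C@@H](C)C(=O)O)cc1OC | intermediate
7 | S-ethyl (2R,3S)-4-(3,4-dimethoxyphenyl)-2,3-dimethyl-4-oxobutanethioate | COc1ccc(C(=O)[C@@H](C)[C@@H](C)C(=O)SCC)cc1OC | intermediate
8 | (2R,3S)-4-(3,4-dimethoxyphenyl)-2,3-dimethyl-4-oxobutanal | COc1ccc(C(=O)[C@@H](C)[C@@H](C)C=O)cc1OC | intermediate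
9 | 1-(benzyloxy)-4-bromo-2-methoxybenzene | COc1cc(Br)ccc1OCc1ccccc1 | starting material
10 | [4-(benzyloxy)-3-methoxyphenyl]lithium | COc1cc([Li])ccc1OCc1ccccc1 | intermediate
11 | [4-(benzyloxy)-3-methoxyphenyl]titanium triisopropoxide | COc1cc([Ti](OC(C)C)(OC(C)C)OC(C)C)ccc1OCc1ccccc1 | intermediate
12 | (3S,4R,5S)-5-[4-(benzyloxy)-3-methoxyphenyl]-2-(3,4-dimethoxyphenyl)-3,4-dimethyloxolan-2-ol, both C2 epimers | COc1cc([C@H]2OC(O)(c3ccc(OC)c(OC)c3)[C@@H](C)[C@H]2C)ccc1OCc1ccccc1 | intermediate
13 | (3S,4R,5S)-5-[4-(benzyloxy)-3-methoxyphenyl]-2-(3,4-dimethoxyphenyl)-3,4-dimethyl-4,5-dihydro-3H-furan-1-ium (2-aryl oxocarbenium ion) | COc1cc([C@H]2[O+]=C(c3ccc(OC)c(OC)c3)[C@@H](C)[C@H]2C)ccc1OCc1ccccc1 | intermediate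
14 | (2R,3S,4R,5S)-5-[4-(benzyloxy)-3-methoxyphenyl]-2-(3,4-dimethoxyphenyl)-3,4-dimethyloxolane, all-cis | COc1cc([C@H]2O[C@@H](c3ccc(OC)c(OC)c3)[C@@H](C)[C@H]2C)ccc1OCc1ccccc1 | intermediate
15 | 4-[(2S,3R,4S,5R)-5-(3,4-dimethoxyphenyl)-3,4-dimethyloxolan-2-yl]-2-methoxyphenol | COc1cc([C@H]2O[C@@H](c3ccc(OC)c(OC)c3)[C@@H](C)[C@H]2C)ccc1O | intermediate
16 | methyl (2R)-2-hydroxypropanoate | C[C@@H](O)C(=O)OC | starting material
17 | (2R)-2-hydroxy-N-methoxy-N-methylpropanamide | C[C@@H](O)C(=O)N(C)OC | intermediate
18 | (3,4-dimethoxyphenyl)magnesium bromide | COc1ccc([Mg]Br)cc1OC | intermediate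
19 | (2R)-1-(3,4-dimethoxyphenyl)-2-hydroxypropan-1-one | COc1ccc(C(=O)[C@@H](C)O)cc1OC | intermediate
20 | (2R)-1-(3,4-dimethoxyphenyl)-1-oxopropan-2-yl 4-methylbenzenesulfonate | COc1ccc(C(=O)[C@@H](C)OS(=O)(=O)c2ccc(C)cc2)cc1OC | intermediate
21 | (2S)-1-(3,4-dimethoxyphenyl)-2-{4-[(2S,3R,4S,5R)-5-(3,4-dimethoxyphenyl)-3,4-dimethyloxolan-2-yl]-2-methoxyphenoxy}propan-1-one | COc1ccc(C(=O)[C@H](C)Oc2ccc([C@H]3O[C@@H](c4ccc(OC)c(OC)c4)[C@@H](C)[C@H]3C)cc2OC)cc1OC | intermediate
22 | (1R,2S)-1-(3,4-dimethoxyphenyl)-2-{4-[(2S,3R,4S,5R)-5-(3,4-dimethoxyphenyl)-3,4-dimethyloxolan-2-yl]-2-methoxyphenoxy}propan-1-ol | COc1ccc([C@@H](O)[C@H](C)Oc2ccc([C@H]3O[C@@H](c4ccc(OC)c(OC)c4)[C@@H](C)[C@H]3C)cc2OC)cc1OC | target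

Total step count: 12. Longest linear sequence: 9 steps (steps 1 to 7, then 11 and 12); steps 8 to 10 form the side-chain branch.

**Steps most likely to fail**

Step 5. The risks are poor Felkin–Anh facial selectivity in the aryl addition and epimerisation of the 1,4-keto aldehyde 8 before it is trapped. The fallback exchanges the order in which aryl and hydride reach the two benzylic carbons. It sets out from 6. Reagent-controlled reduction of the aryl ketone with (+)-B-chlorodiisopinocampheylborane (the antipode that gives (R)-1-arylalkanols, chosen to override the substrate's Felkin preference), followed by acid-promoted lactonisation, should give the all-cis lactone (3R,4S,5R)-5-(3,4-dimethoxyphenyl)-3,4-dimethyloxolan-2-one F1. Aryllithium 10 (from 9, n-BuLi, THF, −78 °C) should then add once to the lactone carbonyl to give the hemiketal (3R,4S,5R)-2-[4-(benzyloxy)-3-methoxyphenyl]-5-(3,4-dimethoxyphenyl)-3,4-dimethyloxolan-2-ol F2. Et3SiH/BF3·OEt2 at −78 °C should deliver hydride anti to the three cis substituents, and the route is rejoined at 14.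

Step 6. The risk is loss of the all-cis arrangement, either by C3 epimerisation through the cyclic enol ether or by ionisation of the C5 benzylic C–O bond under the Lewis acid. The fallback makes the enol ether on purpose and sets C2 and C3 together by hydrogenation. It sets out from 12. Mild dehydration (pyridinium p-toluenesulfonate cat., toluene, molecular sieves) should give the cyclic enol ether (4R,5S)-5-[4-(benzyloxy)-3-methoxyphenyl]-2-(3,4-dimethoxyphenyl)-3,4-dimethyl-4,5-dihydrofuran F3. Hydrogen over Pd/C should add syn from the face opposite the C4 methyl and C5 aryl groups, giving the all-cis ring, and should cleave the benzyl ether in the same operation. The route is rejoined at 15.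

Step 2. The risks are insufficient enantiotopic group selection and sluggish coupling of the electron-rich aryl zinc reagent. Because the oxolane is meso-like, material of the wrong hand ends as a diastereomer that differs only remotely from 22, so 6 would be enriched by crystallisation of an amine salt before going on. The fallback separates the desymmetrisation from the C–C bond formation. It sets out from 2. Cinchona-alkaloid-mediated ring opening with benzyl alcohol (quinidine or quinine, whichever gives the required half ester, toluene, −55 °C) should give (2S,3R)-4-(benzyloxy)-2,3-dimethyl-4-oxobutanoic acid F4. EtSH/DCC/DMAP should give benzyl (2R,3S)-4-(ethylsulfanyl)-2,3-dimethyl-4-oxobutanoate F5. Fukuyama coupling of this thioester with zinc reagent 5 (from 3) under PdCl2(PPh3)2 catalysis should give benzyl (2R,3S)-4-(3,4-dimethoxyphenyl)-2,3-dimethyl-4-oxobutanoate F6. Hydrogenolysis of the benzyl ester (H2, Pd/C, EtOAc) rejoins the route at 6.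

Further compounds
F1 | step 5 | (3R,4S,5R)-5-(3,4-dimethoxyphenyl)-3,4-dimethyloxolan-2-one | O=C1O[C@@H](c2ccc(OC)c(OC)c2)[C@@H](C)[C@H]1C
F2 | step 5 | (3R,4S,5R)-2-[4-(benzyloxy)-3-methoxyphenyl]-5-(3,4-dimethoxyphenyl)-3,4-dimethyloxolan-2-ol | COc1cc(C2(O)O[C@@H](c3ccc(OC)c(OC)c3)[C@@H](C)[C@H]2C)ccc1OCc1ccccc1
F3 | step 6 | (4R,5S)-5-[4-(benzyloxy)-3-methoxyphenyl]-2-(3,4-dimethoxyphenyl)-3,4-dimethyl-4,5-dihydrofuran | COc1cc([C@H]2OC(c3ccc(OC)c(OC)c3)=C(C)[C@H]2C)ccc1OCc1ccccc1
F4 | step 2 | (2S,3R)-4-(benzyloxy)-2,3-dimethyl-4-oxobutanoic acid | OC(=O)[C@@H](C)[C@@H](C)C(=O)OCc1ccccc1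
F5 | step 2 | benzyl (2R,3S)-4-(ethylsulfanyl)-2,3-dimethyl-4-oxobutanoate | CCSC(=O)[C@@H](C)[C@@H](C)C(=O)OCc1ccccc1
F6 | step 2 | benzyl (2R,3S)-4-(3,4-dimethoxyphenyl)-2,3-dimethyl-4-oxobutanoate | COc1ccc(C(=O)[C@@H](C)[C@@H](C)C(=O)OCc2ccccc2)cc1OC
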